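**Conventions and assumptions**

- Atom labels. Ring A: C1 carries the depsidone carbonyl, C2 the ether oxygen, C3 CH2OH, C4 OMe, C5 H, C6 CH3. Ring B: C1' carries the ether oxygen, C2' the ester oxygen, C3' CH3, C4' OH, C5' the γ-lactone carbonyl, C6' the lactol carbon. The lactol carbon in the target SMILES is (R).
- Assumption on configuration: a free 3-hydroxyphthalide epimerises through its open aldehyde acid, so the centre is fixed as an acylal and released last under neutral, water-free conditions; the product is assumed to keep its configuration when isolated cold and stored as a solid away from acid, base and protic solvents.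
- Assumption on the catalyst: an enantiopure isothiourea is proposed in step 18; its sense of induction is to be checked on 3-hydroxyphthalide itself, and that run settles the choice of enantiomer.

## Analysis of the target

Compound 30 is a depsidone: a diaryl ether (C2–O–C1') and an aryl ester (C1–C(=O)–O–C2') close a seven-membered dioxepinone between two benzene rings, and a γ-lactol is fused to ring B across C5' and C6'. The lactol carbon is the only stereocentre, so there is no relative stereochemistry to control, but it is configurationally labile because the lactol equilibrates with the open aldehyde acid. The sensitive groups are the aryl ester (opened by alkoxide or hydroxide), the ring A benzylic alcohol flanked by two oxygens (ionised by strong protic or Lewis acids), the free C4' phenol and the lactol. The synthesis is hard for three reasons. Ring B is hexasubstituted and carries two neighbouring one-carbon groups at different oxidation levels. The diaryl ether has four ortho substituents. The stereocentre can only be set at the very end. The strategy rests on ring B: para oxygens at C1' and C4', a third oxygen at C2' and the methyl at C3' are the array that a 3-alkoxy-4-methylcyclobutenedione passes on unchanged, and C6' and C5' are the two carbons that a 2-propenyl unit adds.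

## Retrosynthetic reasoning

**30 from 29.** The two acyl–oxygen bonds of bis(isobutyrate) 29 are the last bonds broken. Cleavage at the acyl carbon leaves the C–O bonds at the lactol carbon and at the ring A CH2 untouched, so the configuration stored in 29 is passed to 30.

**29 from 28.** The lactol centre is set on racemic lactol 28 by acylation under conditions where its enantiomers interconvert. This is the only point where the stereocentre can be addressed, because every earlier intermediate lacks the lactol.

**28 from 26 and 25.** The lactol is opened to the C5' acid and the C6' acetal (27), the acid is taken back to aldehyde 26, and the C5'–CHO bond is cut to give 25. C5' is the only free position on ring B and sits ortho to the only phenol, so a phenol-directed formylation has no regiochemical choice. The C6' aldehyde stays masked as its acetal so that only C5' is oxidised.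

**25 from 24 and 23.** The lactone C(=O)–O(C2') bond is cut to seco acid 24, whose acid and two phenols are benzyl-protected in 23. An isopropyl ether at C2' was considered first, but its removal needs a boron or aluminium Lewis acid, which neither the acetal nor the ring A benzylic ether would survive. Three benzyl groups fall in one neutral hydrogenolysis instead.

**23 from 19 and 5.** The C2–O ether bond is cut between silyl ether 19 and fluoroarene 5 (via 21 and 22). The fluorine of 5 has a carbonyl group on each side, which compensates electronically for the crowding. The forward step must join two doubly ortho-substituted partners, and releasing the phenoxide 20 from 19 in the flask keeps the phenol next to the acetal from ever being isolated.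

**5 from 1.** The ester carbon comes from carbonylation of bromide 4, the bromine from substitution para to the methoxy group of 3, and the formyl group from metalation of 1 between fluorine and methoxy.

**19 from 15 (key disconnection).** Benzyl ether 19 comes from phenol 18, and 18 is opened across C4'–C5' to cyclobutenone 15. Five of the six ring B substituents are then already in order on a four-membered ring, and no aromatic substitution is needed on ring B. Capping the carbinol as a silyl ether means the annulation frees only the C4' hydroxyl, so the two para oxygens are told apart by construction.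

**15 from 9 and 12.** The bond between the carbinol carbon (future C1') and the alkenyl carbon (future C6') is cut to dione 9 and vinyl bromide 12, joined through vinyllithium 13 and alkoxide 14. The forward addition must go to the carbonyl of 9 that is not part of the vinylogous ester.

**9 from 6; 12 from 10.** Dione 9 comes from dibenzyl squarate 7 by exchange of one benzyloxy group for methyl, and 7 from squaric acid 6. Bromide 12 comes from acetal 10 by bromination to 11 and loss of hydrogen bromide.

## Alternatives that were turned down

**Alternative 1: ether closure on a non-aromatic ring A.**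
- Disconnection: the C2–O ether bond, cut while ring A is still a cyclohexane-1,3-dione already esterified to C2'–O (keto ester A2).
- Forward key step: acid-catalysed dehydration in which the free C1' hydroxyl condenses with the dione carbonyl next to the ester-bearing carbon, giving vinylogous ester A1 and the seven-membered ring; dehydrogenation and O-methylation then make ring A aromatic.
- For: the crowded ether bond forms intramolecularly by condensation, so no intermolecular substitution between two hindered arenes is needed. On this point it is stronger than the chosen route.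
- Against: A2 is an aryl β-keto ester and is prone to acyl transfer. Phenols are poor partners in vinylogous ester formation, and water would have to be driven off with acid while an acetal is present. Aromatising A1 must not eliminate the benzyloxy group next to the enone. Two further steps follow the key step.
- Comparison: ring B must be supplied fully substituted, with its two neighbouring oxygens already differentiated, which is the problem the chosen strategy solves by construction.

**Alternative 2: the lactol centre by acylative dynamic kinetic resolution.**
- Disconnection: the lactol C–O bond between the C5' carboxylate oxygen and the C6' aldehyde carbon, together with the acyl groups.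
- Forward key step: a chiral isothiourea and an anhydride acylate one enantiomer of racemic lactol A4 (identical with 28) while the other equilibrates through the open form, giving bis(isobutyrate) A3 (identical with 29).
- For: it is the only step that addresses the stereocentre, and in principle all of the racemate is converted. On stereocontrol it is stronger than the chosen key step, which creates no stereocentre.
- Against: as the centre of a strategy it says nothing about how hexasubstituted ring B or the depsidone is built, and it puts the highest risk on the last and most valuable intermediate.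
- Comparison: the chosen route adopts this step as step 18. What the chosen strategy adds is a construction of the skeleton on which that step can be run.

**Alternative 3: intramolecular benzannulation of ring A.**
- Disconnection: ring A and the seven-membered ring together, back to diazo keto ester A6, which is tethered through C2'–O to a ring B aryl alkynyl ether at C1'.
- Forward key step: irradiation triggers a Wolff rearrangement to a vinylketene, which adds [2+2] to the alkynyl ether (ketene carbon to the alkyne carbon that becomes C3, and C1 to C2). Ring opening and 6π closure (C4–C5) then give phenol A5, which still needs O-methylation.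
- For: it is the most convergent option; two rings form in one operation and the ether oxygen is already in place. On convergence it is stronger than the chosen route.
- Against: an alkynyl ether of a fully substituted phenol next to an aryl ester is hard to make and to keep. The ketene carries an acyl group and can react as an oxadiene with the electron-rich alkyne. The [2+2] step must close through a strained seven-membered tether.
- Comparison: it spends the benzannulation on ring A, which is available from a commercial fluoroanisole in three steps, and leaves ring B to classical chemistry. The chosen route uses a simple intermolecular precursor and applies the annulation to the difficult ring.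

Key step: step 9

## Route

**Step 1**
Reactants: 1 1-fluoro-3-methoxy-5-methylbenzene
Product: 3 2-fluoro-6-methoxy-4-methylbenzaldehyde, via aryllithium 2 (not isolated)
Conditions: n-BuLi, THF, −78 °C; DMF, −78 °C; aq. NH4Cl
Reagents that add atoms: N,N-dimethylformamide, CN(C)C=O
Why: Directed ortho-metalation removes the proton flanked by fluorine and methoxy, the most acidic and doubly coordinated site; keeping 2 at −78 °C prevents loss of LiF, and DMF delivers the formyl group.

**Step 2**
Reactants: 3 2-fluoro-6-methoxy-4-methylbenzaldehyde
Product: 4 3-bromo-2-fluoro-6-methoxy-4-methylbenzaldehyde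
Conditions: NBS, MeCN, dark, 0 °C to rt
Reagents that add atoms: N-bromosuccinimide, O=C1CCC(=O)N1Br
Why: Electrophilic aromatic bromination should go para to the methoxy group (C3), which is the stronger director; the other free site is ortho to methoxy and shielded by its methyl group, and the aldehyde is meta to both sites. Polar, dark conditions suppress benzylic bromination.

**Step 3**
Reactants: 4 3-bromo-2-fluoro-6-methoxy-4-methylbenzaldehyde
Product: 5 benzyl 2-fluoro-3-formyl-4-methoxy-6-methylbenzoate
Conditions: Pd(OAc)2, Xantphos, CO (1 atm), BnOH, i-Pr2NEt, toluene, 80 °C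
Reagents that add atoms: carbon monoxide, [C-]#[O+]; benzyl alcohol, OCc1ccccc1
Why: Palladium-catalysed alkoxycarbonylation of an aryl bromide: zerovalent palladium inserts into the C–Br bond, CO inserts, and benzyl alcohol cleaves the acyl complex. A neutral alcohol with a hindered amine should not displace the activated fluoride.

**Step 4**
Reactants: 6 squaric acid
Product: 7 dibenzyl squarate
Conditions: BnOH, toluene, reflux, Dean–Stark
Reagents that add atoms: benzyl alcohol, OCc1ccccc1
Why: Azeotropic esterification of the vinylogous diacid, catalysed by its own acidity, as used for other dialkyl squarates.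

**Step 5**
Reactants: 7 dibenzyl squarate
Product: 9 3-(benzyloxy)-4-methylcyclobut-3-ene-1,2-dione, via lithium alkoxide 8 (not isolated)
Conditions: MeLi, THF, −78 °C; (CF3CO)2O, −78 °C; aq. NH4Cl, rt
Reagents that add atoms: methyllithium, [Li]C
Why: 1,2-Addition of the methyl anion to one carbonyl of the symmetrical squarate gives 8; trifluoroacetylation and ionisation, assisted by the remote benzyloxy oxygen, expel one benzyloxy group on work-up. This is the standard conversion of a squarate into a 3-alkoxy-4-alkylcyclobutenedione.

**Step 6**
Reactants: 10 acrolein diethyl acetal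
Product: 11 2,3-dibromo-1,1-diethoxypropane (racemic)
Conditions: Br2, CH2Cl2, solid NaHCO3, −20 °C
Reagents that add atoms: bromine, BrBr
Why: Electrophilic addition of bromine to the terminal alkene; low temperature and an acid scavenger protect the acetal.

**Step 7**
Reactants: 11 2,3-dibromo-1,1-diethoxypropane
Product: 12 2-bromo-3,3-diethoxyprop-1-ene
Conditions: KOt-Bu (1.05 equiv), THF, −20 to 0 °C
Reagents that add atoms: none
Why: E2 loss of HBr: the C2 proton, acidified by bromine and the acetal, is removed with departure of the primary bromide. One equivalent of base at low temperature stops before a second elimination to the alkyne.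

**Step 8**
Reactants: 12 2-bromo-3,3-diethoxyprop-1-ene; 9 3-(benzyloxy)-4-methylcyclobut-3-ene-1,2-dione
Product: 15 3-(benzyloxy)-4-[(tert-butyldimethylsilyl)oxy]-4-(3,3-diethoxyprop-1-en-2-yl)-2-methylcyclobut-2-en-1-one (racemic), via vinyllithium 13 (not isolated), via lithium alkoxide 14 (not isolated)
Conditions: t-BuLi (2.0 equiv), Et2O, −78 °C; 9, THF, −78 °C; TBSOTf, −78 to −40 °C; aq. NaHCO3
Reagents that add atoms: tert-butyldimethylsilyl trifluoromethanesulfonate, CC(C)(C)[Si](C)(C)OS(=O)(=O)C(F)(F)F
Why: Bromine–lithium exchange gives 13, which adds 1,2 to the carbonyl of 9 next to the benzyloxy-bearing carbon; the other carbonyl is the terminus of a vinylogous ester and is deactivated. The lithium alkoxide 14 is silylated in the flask at −78 °C, where the acetal is not touched; the new stereocentre is racemic and is lost in step 9.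

**Step 9 (key step)**
Reactants: 15 3-(benzyloxy)-4-[(tert-butyldimethylsilyl)oxy]-4-(3,3-diethoxyprop-1-en-2-yl)-2-methylcyclobut-2-en-1-one
Product: 18 3-(benzyloxy)-4-[(tert-butyldimethylsilyl)oxy]-5-(diethoxymethyl)-2-methylphenol, via dienylketene 16 (not isolated), via cyclohexadienone 17 (not isolated)
Conditions: toluene (degassed, 0.02 M), 110 °C, Ar
Reagents that add atoms: none
Why: Heating cleaves the bond between the carbonyl carbon and the silyloxy-bearing carbon in a 4π conrotatory opening to dienylketene 16. The silyloxy donor rotates outward, which turns the alkenyl group inward, toward the ketene. A thermal disrotatory 6π electrocyclisation then joins the ketene carbon (future C4') to the unsubstituted alkene terminus (future C5') and closes ring B as a six-membered carbocycle, dienone 17. Enolisation of 17 gives phenol 18, and the aromatisation makes the sequence irreversible. The closest known reaction is the Moore rearrangement of 4-alkenyl-4-hydroxy- and 4-alkenyl-4-alkoxy- or silyloxycyclobutenones to hydroquinones and their monoethers. No stereocentre is formed, and the one in 15 is destroyed. The step needs torquoselectivity, which the oxygen donor on the carbinol carbon secures; the ring B regiochemistry was already fixed in step 8. With the hydroxyl capped the ketene cannot be trapped as a furanone, only the C4' oxygen emerges free, and the acetal and benzyl ether are spectators under neutral thermolysis.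

**Step 10**
Reactants: 18 3-(benzyloxy)-4-[(tert-butyldimethylsilyl)oxy]-5-(diethoxymethyl)-2-methylphenol
Product: 19 [2,4-bis(benzyloxy)-6-(diethoxymethyl)-3-methylphenoxy](tert-butyl)dimethylsilane
Conditions: BnOH, PPh3, DIAD, THF, 0 °C to rt
Reagents that add atoms: benzyl alcohol, OCc1ccccc1
Why: Mitsunobu etherification of the only free phenol; the neutral conditions avoid a phenoxide that could attack or shuffle the aryl silyl ether, and leave the acetal alone.

**Step 11**
Reactants: 19 [2,4-bis(benzyloxy)-6-(diethoxymethyl)-3-methylphenoxy](tert-butyl)dimethylsilane; 5 benzyl 2-fluoro-3-formyl-4-methoxy-6-methylbenzoate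
Product: 21 benzyl 2-[2,4-bis(benzyloxy)-6-(diethoxymethyl)-3-methylphenoxy]-3-formyl-4-methoxy-6-methylbenzoate, via cesium phenoxide 20 (not isolated)
Conditions: CsF, DMF, 4 Å MS, rt to 50 °C
Reagents that add atoms: none
Why: Fluoride cleaves the Si–O bond to phenoxide 20, which adds to C2 of 5; the Meisenheimer complex is stabilised by the ester and the aldehyde on both sides, and the expelled fluoride carries the chain. This is the known nucleophilic aromatic substitution of aryl silyl ethers on activated fluoroarenes, and it keeps the phenoxide next to the acetal at low concentration.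

**Step 12**
Reactants: 21 benzyl 2-[2,4-bis(benzyloxy)-6-(diethoxymethyl)-3-methylphenoxy]-3-formyl-4-methoxy-6-methylbenzoate
Product: 22 benzyl 2-[2,4-bis(benzyloxy)-6-(diethoxymethyl)-3-methylphenoxy]-3-(hydroxymethyl)-4-methoxy-6-methylbenzoate
Conditions: NaBH4, THF/MeOH, 0 °C
Reagents that add atoms: none
Why: Hydride reduction of the aldehyde; the hindered benzyl ester and the acetal are not reduced at 0 °C.

**Step 13**
Reactants: 22 benzyl 2-[2,4-bis(benzyloxy)-6-(diethoxymethyl)-3-methylphenoxy]-3-(hydroxymethyl)-4-methoxy-6-methylbenzoate
Product: 23 benzyl 2-[2,4-bis(benzyloxy)-6-(diethoxymethyl)-3-methylphenoxy]-3-{[(tert-butyldimethylsilyl)oxy]methyl}-4-methoxy-6-methylbenzoate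
Conditions: TBSCl, imidazole, CH2Cl2, rt
Reagents that add atoms: tert-butyldimethylsilyl chloride, CC(C)(C)[Si](C)(C)Cl
Why: Silylation of the primary alcohol, so that it cannot compete with the phenol in the lactonisation; a silyl ether, unlike a benzylic ester, survives the hydrogenolysis that follows.

**Step 14**
Reactants: 23 benzyl 2-[2,4-bis(benzyloxy)-6-(diethoxymethyl)-3-methylphenoxy]-3-{[(tert-butyldimethylsilyl)oxy]methyl}-4-methoxy-6-methylbenzoate
Product: 24 3-{[(tert-butyldimethylsilyl)oxy]methyl}-2-[6-(diethoxymethyl)-2,4-dihydroxy-3-methylphenoxy]-4-methoxy-6-methylbenzoic acid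
Conditions: H2 (1 atm), Pd/C, EtOAc, rt; filtered and used at once
Reagents that add atoms: none
Why: Hydrogenolysis of one benzyl ester and two aryl benzyl ethers, which in a neutral aprotic solvent are cleaved much faster than the benzylic acetal or the benzylic silyl ether; the reaction is stopped after three equivalents of hydrogen.

**Step 15**
Reactants: 24 3-{[(tert-butyldimethylsilyl)oxy]methyl}-2-[6-(diethoxymethyl)-2,4-dihydroxy-3-methylphenoxy]-4-methoxy-6-methylbenzoic acid
Product: 25 depsidone with ring A C3 CH2OTBS, C4 OMe, C6 CH3 and ring B C3' CH3, C4' OH, C5' H, C6' CH(OEt)2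
Conditions: DCC, 4-(dimethylamino)pyridine (cat.), CH2Cl2 (0.002 M), slow addition, rt
Reagents that add atoms: none
Why: Carbodiimide lactonisation of the kind used for depsidones: only the C2' hydroxyl can reach the activated carboxyl (seven-membered ring), while the C4' hydroxyl could react only intermolecularly, which high dilution suppresses.

**Step 16**
Reactants: 25 depsidone with free C4' OH and C5' H
Product: 26 C5'-formyl depsidone (C4' OH, C5' CHO, C6' CH(OEt)2)
Conditions: MgCl2, Et3N, (CH2O)n, MeCN, 70 °C; aq. NH4Cl
Reagents that add atoms: formaldehyde (as paraformaldehyde), C=O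
Why: Magnesium-mediated ortho-formylation of a phenol (Casnati–Skattebøl): the magnesium phenoxide delivers formaldehyde to its only free ortho position, C5', and a second formaldehyde oxidises the benzylic alkoxide. Ring A has no phenol, and the basic medium preserves the acetal.

**Step 17**
Reactants: 26 C5'-formyl depsidone
Product: 28 racemic lactol (the racemate of the target), via carboxylic acid 27 (not isolated)
Conditions: NaClO2, NaH2PO4/Na2HPO4 (pH 6), 2-methyl-2-butene, t-BuOH/THF/H2O, 0 °C to rt; Na2SO3; then 1 M HCl, THF, rt
Reagents that add atoms: sodium chlorite, [Na+].[O-]Cl=O; water, O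
Why: Pinnick oxidation converts the aldehyde into acid 27 while the alkene traps hypochlorite. In aqueous acid the neighbouring carboxyl assists ionisation of the acetal and closes onto the freed aldehyde to give the five-membered lactol as a racemate, and the primary silyl ether is cleaved in the same pot.

**Step 18**
Reactants: 28 racemic lactol
Product: 29 (R)-bis(isobutyrate): lactol O-isobutyrate and ring A CH2O-isobutyrate, C4' OH free
Conditions: 2-phenyl-2,3-dihydrobenzo[d]imidazo[2,1-b]thiazole (10 mol%, enantiomer chosen for the configuration of 29), (i-PrCO)2O, i-Pr2NEt, CHCl3, 0 °C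
Reagents that add atoms: isobutyric anhydride, CC(C)C(=O)OC(=O)C(C)C
Why: Acylative dynamic kinetic resolution of a 3-hydroxyphthalide: the amine keeps the lactol enantiomers in equilibrium through the open aldehyde carboxylate, and the chiral acyl isothiouronium ion acylates the (R)-lactol faster, so the catalyst sets the stereocentre. The primary alcohol is acylated as well; the C4' phenol, hydrogen-bonded to the lactone carbonyl and flanked by methyl, should stay free.

**Step 19**
Reactants: 29 (R)-bis(isobutyrate)
Product: 30 target, (R)-lactol
Conditions: immobilised Candida antarctica lipase B, n-BuOH, t-BuOMe, 30 °C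
Reagents that add atoms: none
Why: Lipase-catalysed alcoholysis, known for acyloxy lactones, attacks the acyl carbons only, so the C–O bonds at the lactol carbon and at the ring A CH2 stay intact and the configuration is retained. The medium is neutral and water-free, and the by-product is a neutral ester.

## Compound list

1 | 1-fluoro-3-methoxy-5-methylbenzene | COc1cc(C)cc(F)c1 | starting material
2 | (2-fluoro-6-methoxy-4-methylphenyl)lithium | [Li]c1c(F)cc(C)cc1OC | intermediate
3 | 2-fluoro-6-methoxy-4-methylbenzaldehyde | COc1cc(C)cc(F)c1C=O | intermediate
4 | 3-bromo-2-fluoro-6-methoxy-4-methylbenzaldehyde | COc1cc(C)c(Br)c(F)c1C=O | intermediate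
5 | benzyl 2-fluoro-3-formyl-4-methoxy-6-methylbenzoate | COc1cc(C)c(C(=O)OCc2ccccc2)c(F)c1C=O | intermediate
6 | squaric acid (3,4-dihydroxycyclobut-3-ene-1,2-dione) | O=C1C(O)=C(O)C1=O | starting material
7 | dibenzyl squarate (3,4-bis(benzyloxy)cyclobut-3-ene-1,2-dione) | O=C1C(=O)C(OCc2ccccc2)=C1OCc1ccccc1 | intermediate
8 | lithium 2,3-bis(benzyloxy)-1-methyl-4-oxocyclobut-2-en-1-olate (racemic) | CC1(O[Li])C(OCc2ccccc2)=C(OCc2ccccc2)C1=O | intermediate
9 | 3-(benzyloxy)-4-methylcyclobut-3-ene-1,2-dione | CC1=C(OCc2ccccc2)C(=O)C1=O | intermediate
10 | acrolein diethyl acetal (3,3-diethoxyprop-1-ene) | C=CC(OCC)OCC | starting material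
11 | 2,3-dibromo-1,1-diethoxypropane (racemic) | CCOC(OCC)C(Br)CBr | intermediate
12 | 2-bromo-3,3-diethoxyprop-1-ene | C=C(Br)C(OCC)OCC | intermediate
13 | (3,3-diethoxyprop-1-en-2-yl)lithium | [Li]C(=C)C(OCC)OCC | intermediate
14 | lithium 2-(benzyloxy)-1-(3,3-diethoxyprop-1-en-2-yl)-3-methyl-4-oxocyclobut-2-en-1-olate (racemic) | CC1=C(OCc2ccccc2)C(O[Li])(C(=C)C(OCC)OCC)C1=O | intermediate
15 | 3-(benzyloxy)-4-[(tert-butyldimethylsilyl)oxy]-4-(3,3-diethoxyprop-1-en-2-yl)-2-methylcyclobut-2-en-1-one (racemic) | CC1=C(OCc2ccccc2)C(O[Si](C)(C)C(C)(C)C)(C(=C)C(OCC)OCC)C1=O | intermediate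
16 | (3Z)-3-(benzyloxy)-4-[(tert-butyldimethylsilyl)oxy]-5-(diethoxymethyl)-2-methylhexa-1,3,5-trien-1-one | O=C=C(C)/C(OCc1ccccc1)=C(/O[Si](C)(C)C(C)(C)C)C(=C)C(OCC)OCC | intermediate
17 | 3-(benzyloxy)-4-[(tert-butyldimethylsilyl)oxy]-5-(diethoxymethyl)-2-methylcyclohexa-2,4-dien-1-one | O=C1CC(C(OCC)OCC)=C(O[Si](C)(C)C(C)(C)C)C(OCc2ccccc2)=C1C | intermediate
18 | 3-(benzyloxy)-4-[(tert-butyldimethylsilyl)oxy]-5-(diethoxymethyl)-2-methylphenol | Cc1c(O)cc(C(OCC)OCC)c(O[Si](C)(C)C(C)(C)C)c1OCc1ccccc1 | intermediate
19 | [2,4-bis(benzyloxy)-6-(diethoxymethyl)-3-methylphenoxy](tert-butyl)dimethylsilane | Cc1c(OCc2ccccc2)cc(C(OCC)OCC)c(O[Si](C)(C)C(C)(C)C)c1OCc1ccccc1 | intermediate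
20 | cesium 2,4-bis(benzyloxy)-6-(diethoxymethyl)-3-methylphenolate | Cc1c(OCc2ccccc2)cc(C(OCC)OCC)c([O-])c1OCc1ccccc1.[Cs+] | intermediate
21 | benzyl 2-[2,4-bis(benzyloxy)-6-(diethoxymethyl)-3-methylphenoxy]-3-formyl-4-methoxy-6-methylbenzoate | COc1cc(C)c(C(=O)OCc2ccccc2)c(Oc2c(OCc3ccccc3)c(C)c(OCc3ccccc3)cc2C(OCC)OCC)c1C=O | intermediate
22 | benzyl 2-[2,4-bis(benzyloxy)-6-(diethoxymethyl)-3-methylphenoxy]-3-(hydroxymethyl)-4-methoxy-6-methylbenzoate | COc1cc(C)c(C(=O)OCc2ccccc2)c(Oc2c(OCc3ccccc3)c(C)c(OCc3ccccc3)cc2C(OCC)OCC)c1CO | intermediate
23 | benzyl 2-[2,4-bis(benzyloxy)-6-(diethoxymethyl)-3-methylphenoxy]-3-{[(tert-butyldimethylsilyl)oxy]methyl}-4-methoxy-6-methylbenzoate | COc1cc(C)c(C(=O)OCc2ccccc2)c(Oc2c(OCc3ccccc3)c(C)c(OCc3ccccc3)cc2C(OCC)OCC)c1CO[Si](C)(C)C(C)(C)C | intermediate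
24 | 3-{[(tert-butyldimethylsilyl)oxy]methyl}-2-[6-(diethoxymethyl)-2,4-dihydroxy-3-methylphenoxy]-4-methoxy-6-methylbenzoic acid | COc1cc(C)c(C(=O)O)c(Oc2c(O)c(C)c(O)cc2C(OCC)OCC)c1CO[Si](C)(C)C(C)(C)C | intermediate
25 | depsidone: ring A C3 CH2OTBS, C4 OMe, C6 CH3; ring B C3' CH3, C4' OH, C5' H, C6' CH(OEt)2 | COc1cc(C)c2c(c1CO[Si](C)(C)C(C)(C)C)Oc1c(c(C)c(O)cc1C(OCC)OCC)OC2=O | intermediate
26 | C5'-formyl depsidone: as 25 with CHO at C5' | COc1cc(C)c2c(c1CO[Si](C)(C)C(C)(C)C)Oc1c(c(C)c(O)c(C=O)c1C(OCC)OCC)OC2=O | intermediate
27 | C5'-carboxylic acid: as 25 with CO2H at C5' | COc1cc(C)c2c(c1CO[Si](C)(C)C(C)(C)C)Oc1c(c(C)c(O)c(C(=O)O)c1C(OCC)OCC)OC2=O | intermediate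
28 | racemic lactol: depsidone with ring A C3 CH2OH and the γ-lactol fused at C5'/C6', both lactol configurations | COc1cc(C)c2c(c1CO)Oc1c(c(C)c(O)c3c1C(O)OC3=O)OC2=O | intermediate
29 | (R)-bis(isobutyrate): isobutyrates on the lactol oxygen and on the ring A CH2O, C4' OH free | COc1cc(C)c2c(c1COC(=O)C(C)C)Oc1c(c(C)c(O)c3c1[C@H](OC(=O)C(C)C)OC3=O)OC2=O | intermediate
30 | target: (R)-lactol depsidone, CNP0367167.1 | COc1cc(C)c2c(c1CO)Oc1c(c(C)c(O)c3c1[C@H](O)OC3=O)OC2=O | target

## Step count and risks

Total: 19 steps. Longest linear sequence: 14 steps (from 6 through steps 4, 5, 8–19, or from 10 through steps 6–19); the ring A branch is three steps.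

**Step 9 (key step).** The bulky silyloxy group may rotate outward less cleanly than a hydroxyl, so that part of the ketene cannot reach the alkene terminus and is lost to oligomerisation; the acetal may also lose ethanol at 110 °C. Fallback: set out from alkoxide 14 and quench it with aqueous NH4Cl to the free carbinol 3-(benzyloxy)-4-(3,3-diethoxyprop-1-en-2-yl)-4-hydroxy-2-methylcyclobut-2-en-1-one F1, the substrate with the smallest and most strongly outward-rotating donor. Thermolysis under argon gives the hydroquinone 3-(benzyloxy)-5-(diethoxymethyl)-2-methylbenzene-1,4-diol F2, which is benzylated without storage (BnBr, K2CO3, acetone) at the unhindered C4' hydroxyl to 2,4-bis(benzyloxy)-6-(diethoxymethyl)-3-methylphenol F3. F3 is coupled as the free phenol with 5 (K2CO3, DMF) and the route is rejoined at 21.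

**Step 11.** Two doubly ortho-substituted partners must meet; slow substitution would let the phenoxide decay by loss of ethoxide from the neighbouring acetal or attack the benzyl ester in an acyl transfer. Fallback: set out from 19 and the less crowded bromo aldehyde 4. The CsF-mediated substitution gives 2-[2,4-bis(benzyloxy)-6-(diethoxymethyl)-3-methylphenoxy]-3-bromo-6-methoxy-4-methylbenzaldehyde F4, and palladium-catalysed benzyloxycarbonylation of its bromide (Pd(OAc)2, Xantphos, CO under pressure, BnOH, i-Pr2NEt) brings the route back at 21. The ether is thus made before, rather than after, the ester carbon is installed.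

**Step 16.** Methoxide bound to magnesium is formed in the formylation and may open the depsidone by methanolysis; attack at C5', shielded by the acetal, may also be slow. Fallback: set out from seco acid 24 and formylate before the lactone exists. This gives 3-{[(tert-butyldimethylsilyl)oxy]methyl}-2-[6-(diethoxymethyl)-5-formyl-2,4-dihydroxy-3-methylphenoxy]-4-methoxy-6-methylbenzoic acid F5, in which the C4' hydroxyl is tied up by the new aldehyde; DCC lactonisation then returns to the route at 26.

**Step 17.** Hydrolysis of the acetal may outrun the chlorite oxidation, which would expose the second aldehyde and lead to over-oxidation of both carbons; chlorination of ring A by unscavenged hypochlorite is a lesser risk. Fallback: set out from 25 and avoid the aldehyde altogether. Ortho-bromination (NBS, i-Pr2NH cat., CH2Cl2) gives the C5'-bromo depsidone F6, and palladium-catalysed carbonylation with benzyl alcohol gives the C5'-benzyl ester F7. Hydrogenolysis (H2, Pd/C, EtOAc) returns to the route at acid 27, which is hydrolysed to 28 as in the second stage of step 17.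

**Step 18.** For this crowded, internally hydrogen-bonded lactol, ring opening may be slower than acylation, so the resolution stops being dynamic and selectivity and conversion fall; partial acylation of the phenol is a second risk. Fallback: set out from 28 and acylate without a chiral catalyst (isobutyric anhydride, 4-(dimethylamino)pyridine, i-Pr2NEt) to the racemic bis(isobutyrate) F8. The enantiomers are separated by preparative chromatography on a chiral stationary phase, the (R)-enantiomer being 29, where the route is rejoined. The (S)-bis(isobutyrate) F9 is deacylated as in step 19 and returned to the pool as racemising 28.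

**Step 19.** The enzyme may work slowly on two branched esters of a bulky substrate, giving the freed lactol time to epimerise through ring opening; the lipase may also cleave the depsidone ester. Fallback: set out from 28 and run the resolution of step 18 with pent-4-enoic anhydride, giving the (R)-bis(pent-4-enoate) F10. Its acyl groups are removed chemically by iodolactonisation (I2, THF/H2O, NaHCO3, 0 °C), which again breaks only the acyl–oxygen bonds, and this returns to the route at 30.

## Further compounds

F1 | step 9 | 3-(benzyloxy)-4-(3,3-diethoxyprop-1-en-2-yl)-4-hydroxy-2-methylcyclobut-2-en-1-one (racemic) | CC1=C(OCc2ccccc2)C(O)(C(=C)C(OCC)OCC)C1=O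
F2 | step 9 | 3-(benzyloxy)-5-(diethoxymethyl)-2-methylbenzene-1,4-diol | Cc1c(O)cc(C(OCC)OCC)c(O)c1OCc1ccccc1
F3 | step 9 | 2,4-bis(benzyloxy)-6-(diethoxymethyl)-3-methylphenol | Cc1c(OCc2ccccc2)cc(C(OCC)OCC)c(O)c1OCc1ccccc1
F4 | step 11 | 2-[2,4-bis(benzyloxy)-6-(diethoxymethyl)-3-methylphenoxy]-3-bromo-6-methoxy-4-methylbenzaldehyde | COc1cc(C)c(Br)c(Oc2c(OCc3ccccc3)c(C)c(OCc3ccccc3)cc2C(OCC)OCC)c1C=O
F5 | step 16 | 3-{[(tert-butyldimethylsilyl)oxy]methyl}-2-[6-(diethoxymethyl)-5-formyl-2,4-dihydroxy-3-methylphenoxy]-4-methoxy-6-methylbenzoic acid | COc1cc(C)c(C(=O)O)c(Oc2c(O)c(C)c(O)c(C=O)c2C(OCC)OCC)c1CO[Si](C)(C)C(C)(C)C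
F6 | step 17 | C5'-bromo depsidone: as 25 with Br at C5' | COc1cc(C)c2c(c1CO[Si](C)(C)C(C)(C)C)Oc1c(c(C)c(O)c(Br)c1C(OCC)OCC)OC2=O
F7 | step 17 | C5'-benzyl ester depsidone: as 25 with CO2Bn at C5' | COc1cc(C)c2c(c1CO[Si](C)(C)C(C)(C)C)Oc1c(c(C)c(O)c(C(=O)OCc3ccccc3)c1C(OCC)OCC)OC2=O
F8 | step 18 | racemic bis(isobutyrate) of 28 | COc1cc(C)c2c(c1COC(=O)C(C)C)Oc1c(c(C)c(O)c3c1C(OC(=O)C(C)C)OC3=O)OC2=O
F9 | step 18 | (S)-bis(isobutyrate), enantiomer of 29 | COc1cc(C)c2c(c1COC(=O)C(C)C)Oc1c(c(C)c(O)c3c1[C@@H](OC(=O)C(C)C)OC3=O)OC2=O
F10 | step 19 | (R)-bis(pent-4-enoate) of the target | COc1cc(C)c2c(c1COC(=O)CCC=C)Oc1c(c(C)c(O)c3c1[C@H](OC(=O)CCC=C)OC3=O)OC2=O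
A1 | alternative 1 | dioxepinone-fused 3-aryloxycyclohexenone (racemic diastereomers) | CC1CC(=O)C(COCc2ccccc2)=C2Oc3c(C(OC)OC)c(C(=O)OC)c(OC)c(C)c3OC(=O)C12
A2 | alternative 1 | aryl ester of the 2-(benzyloxymethyl)-5-methylcyclohexane-1,3-dione-4-carboxylic acid with free C1' hydroxyl | CC1CC(=O)C(COCc2ccccc2)C(=O)C1C(=O)Oc1c(O)c(C(OC)OC)c(C(=O)OC)c(OC)c1C
A3 | alternative 2 | (R)-bis(isobutyrate) of the target (same structure as 29) | COc1cc(C)c2c(c1COC(=O)C(C)C)Oc1c(c(C)c(O)c3c1[C@H](OC(=O)C(C)C)OC3=O)OC2=O
A4 | alternative 2 | racemic lactol (same structure as 28) | COc1cc(C)c2c(c1CO)Oc1c(c(C)c(O)c3c1C(O)OC3=O)OC2=O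
A5 | alternative 3 | depsidone with free ring A C4 phenol, C4' methyl ether, C5' methyl ester, C6' dimethyl acetal | Oc1cc(C)c2c(c1CO[Si](C)(C)C(C)(C)C)Oc1c(c(C)c(OC)c(C(=O)OC)c1C(OC)OC)OC2=O
A6 | alternative 3 | aryl 2-diazo-4-methyl-3-oxopent-4-enoate tethered to the C1' alkynyl ether | C=C(C)C(=O)C(=[N+]=[N-])C(=O)Oc1c(C)c(OC)c(C(=O)OC)c(C(OC)OC)c1OC#CCO[Si](C)(C)C(C)(C)C
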